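**Retrosynthetic overview**
1. Endgame: the C8 angelate and the C3 acetate are attached last to a bicyclic core that carries C3–OH, C10–OH and a C8 silyl ether.
2. Key disconnections, both answered by CrCl2 in one flask: C1–C10 (alkenyl iodide + methyl ketone, closes the ten-membered ring) and C6–C7 with O6–C12 (2-(methoxycarbonyl)allyl bromide + aldehyde, then lactonisation). Ring order: lactone first, carbocycle second.
3. Enabling feature: C10 is a tertiary carbinol bonded directly to the E C1=C2 alkene (retron of alkenyl-metal + ketone). The ring C1–C10 is folded by the cis C6–C7 fusion to the α-methylene-γ-lactone (O6–C12–C11=C13) and by the Z C4=C5 alkene, so that C1 and C10 face each other.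
4. Fragment A (C1–C6, C15): a butenolide-derived lactol; C3 from a catalytic asymmetric alkynylation, Z C4=C5 from syn-carbocupration and lactonisation.
5. Fragment B (C7–C14): an allylic bromide; C8 from a catalytic asymmetric glyoxylate-ene reaction, the acrylate from a Morita–Baylis–Hillman reaction and SN2′ bromination.

Key step: step 12

Remark: locants C1–C15 are germacrane locants of the target (C1=C2, C3–OAc, C4=C5, C6–O lactone, C7, C8–OAng, C9, C10–OH, C11=C13, C12 lactone carbonyl, C14 on C10, C15 on C4).
Assumption: (S,S)-ProPhenol is taken to deliver the 4R carbinol in step 2; if the sense is the reverse, (R,R)-ProPhenol is used with no other change.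

**Fragment A**

Step 1
Reactants: 1 (E)-3-(tributylstannyl)prop-2-en-1-ol
Product: 2 (E)-3-(tributylstannyl)prop-2-enal
Conditions: activated MnO2 (excess), CH2Cl2, rt
Reagents that add atoms: none
Why: MnO2 oxidation of an allylic alcohol is selective for the allylic position and should leave the alkenylstannane and its E geometry untouched.

Step 2
Reactants: 2 (E)-3-(tributylstannyl)prop-2-enal; 3 methyl propiolate
Product: 4 methyl (4R,5E)-4-hydroxy-6-(tributylstannyl)hex-5-en-2-ynoate
Conditions: 3 (3 equiv), Me2Zn (3 equiv), (S,S)-ProPhenol (10 mol%), Ph3P=O (20 mol%), toluene, 0 °C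
Reagents that add atoms: none
Why: Zinc–ProPhenol-catalysed asymmetric alkynylation of an enal; the dinuclear zinc catalyst delivers the alkynylzinc to one aldehyde face and so sets C3 (R).

Step 3
Reactants: 4 methyl (4R,5E)-4-hydroxy-6-(tributylstannyl)hex-5-en-2-ynoate
Product: 6 (5R)-4-methyl-5-[(E)-2-(tributylstannyl)ethenyl]furan-2(5H)-one, via Z-hydroxy enoate 5 (not isolated)
Conditions: Me2CuLi (2.5 equiv), THF, −78 °C; AcOH, −78 °C → rt
Reagents that add atoms: lithium dimethylcuprate Me2CuLi, [Li+].C[Cu-]C
Why: syn-Carbocupration of the ynoate puts methyl and copper cis, so cold protonation should give the Z-enoate 5, whose γ-hydroxyl lactonises and locks the Z C4=C5 alkene in a ring; C3 is not touched.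

Step 4
Reactants: 6 (5R)-4-methyl-5-[(E)-2-(tributylstannyl)ethenyl]furan-2(5H)-one
Product: 7 (5R)-5-[(E)-2-iodoethenyl]-4-methylfuran-2(5H)-one
Conditions: I2 (1.05 equiv), CH2Cl2, 0 °C
Reagents that add atoms: iodine, II
Why: Iododestannylation proceeds with retention of alkene geometry, and the electron-poor butenolide alkene should not react with iodine.

Step 5
Reactants: 7 (5R)-5-[(E)-2-iodoethenyl]-4-methylfuran-2(5H)-one
Product: 8 (5R)-5-[(E)-2-iodoethenyl]-4-methyl-2,5-dihydrofuran-2-ol (both anomers)
Conditions: i-Bu2AlH (1.1 equiv), CH2Cl2, −78 °C; aq. potassium sodium tartrate (KNaC4H4O6)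
Reagents that add atoms: none
Why: Half-reduction of a lactone stops at the aluminium hemiacetal at −78 °C; the lactol is the ring-closed, Z-locked form of the C6 aldehyde and is used at once after a neutral work-up to avoid dehydration to the furan.

**Fragment B**

Step 6
Reactants: 9 ethyl glyoxylate; 10 isobutene
Product: 11 ethyl (2R)-2-hydroxy-4-methylpent-4-enoate
Conditions: (R)-BINOL (10 mol%), TiCl2(Oi-Pr)2 (10 mol%), 4 Å molecular sieves, CH2Cl2, −30 °C
Reagents that add atoms: none
Why: Catalytic asymmetric glyoxylate-ene reaction; the BINOL–titanium Lewis acid blocks one face of the aldehyde and sets C8 (R), and the methallyl group is the masked C10 methyl ketone.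

Step 7
Reactants: 11 ethyl (2R)-2-hydroxy-4-methylpent-4-enoate
Product: 12 ethyl (2R)-2-[(tert-butyldimethylsilyl)oxy]-4-methylpent-4-enoate
Conditions: TBSCl, imidazole, DMF, rt
Reagents that add atoms: tert-butyldimethylsilyl chloride, CC(C)(C)[Si](C)(C)Cl
Why: Standard silylation of a secondary alcohol; a silyl ether is a poor leaving group and should survive the later allylchromium stage.

Step 8
Reactants: 12 ethyl (2R)-2-[(tert-butyldimethylsilyl)oxy]-4-methylpent-4-enoate
Product: 13 (2R)-2-[(tert-butyldimethylsilyl)oxy]-4-methylpent-4-enal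
Conditions: i-Bu2AlH (1.05 equiv), CH2Cl2, −78 °C; aq. potassium sodium tartrate (KNaC4H4O6)
Reagents that add atoms: none
Why: Partial reduction of an α-silyloxy ester, whose tetrahedral aluminium intermediate is stable at −78 °C; the aldehyde is used crude so that C8 should not epimerise.

Step 9
Reactants: 13 (2R)-2-[(tert-butyldimethylsilyl)oxy]-4-methylpent-4-enal; 14 methyl acrylate
Product: 15 methyl (4R)-4-[(tert-butyldimethylsilyl)oxy]-3-hydroxy-6-methyl-2-methylidenehept-6-enoate (both C3 epimers)
Conditions: 14 (5 equiv), DABCO (0.5 equiv), MeOH (2 equiv), rt, several days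
Reagents that add atoms: none
Why: Morita–Baylis–Hillman reaction; the new carbinol centre (C7) is formed without control, which does not matter because it becomes sp2 in step 11.

Step 10
Reactants: 15 methyl (4R)-4-[(tert-butyldimethylsilyl)oxy]-3-hydroxy-6-methyl-2-methylidenehept-6-enoate
Product: 16 methyl (4R)-4-[(tert-butyldimethylsilyl)oxy]-3-hydroxy-2-methylidene-6-oxoheptanoate (both C3 epimers)
Conditions: O3 (1 equiv, indicator dye), CH2Cl2/MeOH, −78 °C; Me2S, −78 °C → rt
Reagents that add atoms: ozone, [O-][O+]=O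
Why: Ozonolysis should cleave the electron-rich 1,1-disubstituted alkene far faster than the electron-poor acrylate, unmasking the C10 methyl ketone.

Step 11
Reactants: 16 methyl (4R)-4-[(tert-butyldimethylsilyl)oxy]-3-hydroxy-2-methylidene-6-oxoheptanoate
Product: 17 methyl (2Z,4R)-2-(bromomethyl)-4-[(tert-butyldimethylsilyl)oxy]-6-oxohept-2-enoate
Conditions: NBS, Me2S, CH2Cl2, 0 °C → rt
Reagents that add atoms: N-bromosuccinimide, O=C1CCC(=O)N1Br
Why: Sulfonium activation of the allylic alcohol and SN2′ attack of bromide should give the thermodynamically preferred Z-configured 2-(bromomethyl)alkenoate (C8 cis to CH2Br), erasing the C7 carbinol centre.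

**Union and endgame**

Step 12
Reactants: 8 (5R)-5-[(E)-2-iodoethenyl]-4-methyl-2,5-dihydrofuran-2-ol; 17 methyl (2Z,4R)-2-(bromomethyl)-4-[(tert-butyldimethylsilyl)oxy]-6-oxohept-2-enoate
Product: 20 (3R,6R,7R,8R,10R)-8-[(tert-butyldimethylsilyl)oxy]-3,10-dihydroxygermacra-1(2)E,4Z,11(13)-trien-12,6-olide, via seco hydroxy ester 18 (not isolated), via seco cis-lactone 19 (not isolated)
Conditions: CrCl2 (nickel-free, 4 equiv), THF (0.1 M), 0 °C → rt; then DMSO/THF to 2 mM, NiCl2 (0.2 equiv), CrCl2 (10 equiv), rt → 40 °C; aq. NH4Cl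
Reagents that add atoms: none
Why: Nickel-free CrCl2 (divalent chromium) reduces only the allylic C–Br bond of 17; the trivalent 2-(methoxycarbonyl)allylchromium adds through C7 to the open (Z)-4-hydroxy-enal tautomer of 8 in a chair Zimmerman–Traxler transition state, the chromium alkoxide lactonises (18 → 19), and only when NiCl2 is added does zerovalent nickel insert into the C1–I bond and hand the alkenyl group to chromium, which adds to the C10 ketone. The closest known reaction types are the chromium-mediated 2-(alkoxycarbonyl)allylation–lactonisation of aldehydes and the Nozaki–Hiyama–Kishi cyclisation of an alkenyl iodide onto a carbonyl group, run here one after the other in the same flask. The lactone closes 5-exo-trig (O6 onto the ester C12) and the carbocycle closes 10-exo-trig (C1 onto C10=O) with retention of the E C1=C2 geometry. C6 and C7 are set together: the Z-configured allylchromium (C8 cis to CH2Cr) must carry C8 axial in the chair, which gives the syn adduct and hence the cis-lactone, and the C7 face is chosen by C8, whose C–H eclipses the alkene (A(1,3) strain) so that the aldehyde enters anti to the bulky silyloxy group (Felkin–Anh-type induction). C10 is set by the β-silyloxy ketone, which by the 1,3-anti polar model presents the face that puts the new hydroxyl anti to O8, as the target requires. The step needs halide order (allyl bromide before alkenyl iodide, secured by withholding nickel), carbonyl order (the allylchromium takes the aldehyde and leaves the methyl ketone as the only electrophile for the alkenylchromium) and ring closure over oligomerisation, secured by high dilution and by the cis-lactone and the Z C4=C5 alkene, which hold C1 and C10 on the same side.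

Step 13
Reactants: 20 (3R,6R,7R,8R,10R)-8-[(tert-butyldimethylsilyl)oxy]-3,10-dihydroxygermacra-1(2)E,4Z,11(13)-trien-12,6-olide
Product: 21 (3R,6R,7R,8R,10R)-3-acetoxy-8-[(tert-butyldimethylsilyl)oxy]-10-hydroxygermacra-1(2)E,4Z,11(13)-trien-12,6-olide
Conditions: Ac2O (1.5 equiv), pyridine, DMAP (cat.), CH2Cl2, 0 °C
Reagents that add atoms: acetic anhydride, CC(=O)OC(C)=O
Why: Chemoselective acylation; the secondary allylic C3 hydroxyl should be acetylated while the tertiary C10 hydroxyl stays free.

Step 14
Reactants: 21 (3R,6R,7R,8R,10R)-3-acetoxy-8-[(tert-butyldimethylsilyl)oxy]-10-hydroxygermacra-1(2)E,4Z,11(13)-trien-12,6-olide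
Product: 22 (3R,6R,7S,8R,10R)-3-acetoxy-8,10-dihydroxygermacra-1(2)E,4Z,11(13)-trien-12,6-olide
Conditions: HF·pyridine, pyridine/THF, 0 °C → rt
Reagents that add atoms: none
Why: Fluoride-driven desilylation under buffered conditions, which should spare the bis-allylic acetate, the tertiary allylic alcohol and the α-methylene lactone (the C7 descriptor changes only through priority, not through geometry).

Step 15
Reactants: 22 (3R,6R,7S,8R,10R)-3-acetoxy-8,10-dihydroxygermacra-1(2)E,4Z,11(13)-trien-12,6-olide; 23 angelic acid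
Product: 25 (3aS,4R,6R,7E,9R,10Z,11aR)-9-acetoxy-6-hydroxy-6,10-dimethyl-3-methylidene-2-oxo-2,3,3a,4,5,6,9,11a-octahydrocyclodeca[b]furan-4-yl (Z)-2-methylbut-2-enoate, via mixed anhydride 24 (not isolated)
Conditions: 23, 2,4,6-trichlorobenzoyl chloride, Et3N, toluene, rt; then 22, DMAP, toluene, 60 °C
Reagents that add atoms: none
Why: Yamaguchi esterification; the mixed anhydride should acylate the secondary C8 hydroxyl and not the tertiary C10 hydroxyl, and this activation mode is the one that best keeps the Z geometry of the angeloyl group.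

**Compound list**
1 | (E)-3-(tributylstannyl)prop-2-en-1-ol | CCCC[Sn](CCCC)(CCCC)/C=C/CO | starting material
2 | (E)-3-(tributylstannyl)prop-2-enal | CCCC[Sn](CCCC)(CCCC)/C=C/C=O | intermediate
3 | methyl propiolate | C#CC(=O)OC | starting material
4 | methyl (4R,5E)-4-hydroxy-6-(tributylstannyl)hex-5-en-2-ynoate | COC(=O)C#C[C@H](O)/C=C/[Sn](CCCC)(CCCC)CCCC | intermediate
5 | methyl (2Z,4R,5E)-4-hydroxy-3-methyl-6-(tributylstannyl)hexa-2,5-dienoate (not isolated) | COC(=O)/C=C(/C)[C@H](O)/C=C/[Sn](CCCC)(CCCC)CCCC | intermediate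
6 | (5R)-4-methyl-5-[(E)-2-(tributylstannyl)ethenyl]furan-2(5H)-one | O=C1C=C(C)[C@@H](/C=C/[Sn](CCCC)(CCCC)CCCC)O1 | intermediate
7 | (5R)-5-[(E)-2-iodoethenyl]-4-methylfuran-2(5H)-one | O=C1C=C(C)[C@@H](/C=C/I)O1 | intermediate
8 | (5R)-5-[(E)-2-iodoethenyl]-4-methyl-2,5-dihydrofuran-2-ol (both anomers) | OC1C=C(C)[C@@H](/C=C/I)O1 | intermediate
9 | ethyl glyoxylate | CCOC(=O)C=O | starting material
10 | isobutene | CC(C)=C | starting material
11 | ethyl (2R)-2-hydroxy-4-methylpent-4-enoate | CCOC(=O)[C@H](O)CC(C)=C | intermediate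
12 | ethyl (2R)-2-[(tert-butyldimethylsilyl)oxy]-4-methylpent-4-enoate | CCOC(=O)[C@H](O[Si](C)(C)C(C)(C)C)CC(C)=C | intermediate
13 | (2R)-2-[(tert-butyldimethylsilyl)oxy]-4-methylpent-4-enal | O=C[C@H](O[Si](C)(C)C(C)(C)C)CC(C)=C | intermediate
14 | methyl acrylate | C=CC(=O)OC | starting material
15 | methyl (4R)-4-[(tert-butyldimethylsilyl)oxy]-3-hydroxy-6-methyl-2-methylidenehept-6-enoate (both C3 epimers) | COC(=O)C(=C)C(O)[C@H](O[Si](C)(C)C(C)(C)C)CC(C)=C | intermediate
16 | methyl (4R)-4-[(tert-butyldimethylsilyl)oxy]-3-hydroxy-2-methylidene-6-oxoheptanoate (both C3 epimers) | COC(=O)C(=C)C(O)[C@H](O[Si](C)(C)C(C)(C)C)CC(C)=O | intermediate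
17 | methyl (2Z,4R)-2-(bromomethyl)-4-[(tert-butyldimethylsilyl)oxy]-6-oxohept-2-enoate | COC(=O)/C(CBr)=C/[C@H](O[Si](C)(C)C(C)(C)C)CC(C)=O | intermediate
18 | methyl (3R,4R,5Z,7R,8E)-3-{(1R)-1-[(tert-butyldimethylsilyl)oxy]-3-oxobutyl}-4,7-dihydroxy-9-iodo-6-methyl-2-methylidenenona-5,8-dienoate (seco hydroxy ester, not isolated) | COC(=O)C(=C)[C@H]([C@H](O)/C=C(/C)[C@H](O)/C=C/I)[C@@H](CC(C)=O)O[Si](C)(C)C(C)(C)C | intermediate
19 | (4R,5R)-4-{(1R)-1-[(tert-butyldimethylsilyl)oxy]-3-oxobutyl}-5-[(1Z,3R,4E)-3-hydroxy-5-iodo-2-methylpenta-1,4-dien-1-yl]-3-methylideneoxolan-2-one (seco cis-lactone, not isolated) | C=C1C(=O)O[C@H](/C=C(/C)[C@H](O)/C=C/I)[C@@H]1[C@@H](CC(C)=O)O[Si](C)(C)C(C)(C)C | intermediate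
20 | (3R,6R,7R,8R,10R)-8-[(tert-butyldimethylsilyl)oxy]-3,10-dihydroxygermacra-1(2)E,4Z,11(13)-trien-12,6-olide | C=C1C(=O)O[C@@H]2/C=C(/C)[C@H](O)/C=C/[C@](C)(O)C[C@@H](O[Si](C)(C)C(C)(C)C)[C@H]12 | intermediate
21 | (3R,6R,7R,8R,10R)-3-acetoxy-8-[(tert-butyldimethylsilyl)oxy]-10-hydroxygermacra-1(2)E,4Z,11(13)-trien-12,6-olide | C=C1C(=O)O[C@@H]2/C=C(/C)[C@H](OC(C)=O)/C=C/[C@](C)(O)C[C@@H](O[Si](C)(C)C(C)(C)C)[C@H]12 | intermediate
22 | (3R,6R,7S,8R,10R)-3-acetoxy-8,10-dihydroxygermacra-1(2)E,4Z,11(13)-trien-12,6-olide | C=C1C(=O)O[C@@H]2/C=C(/C)[C@H](OC(C)=O)/C=C/[C@](C)(O)C[C@@H](O)[C@H]12 | intermediate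
23 | angelic acid, (Z)-2-methylbut-2-enoic acid | C/C=C(/C)C(=O)O | starting material
24 | (Z)-2-methylbut-2-enoic 2,4,6-trichlorobenzoic anhydride (not isolated) | C/C=C(/C)C(=O)OC(=O)c1c(Cl)cc(Cl)cc1Cl | intermediate
25 | CNP0181631.1, (3aS,4R,6R,7E,9R,10Z,11aR)-9-acetoxy-6-hydroxy-6,10-dimethyl-3-methylidene-2-oxo-2,3,3a,4,5,6,9,11a-octahydrocyclodeca[b]furan-4-yl (Z)-2-methylbut-2-enoate | C=C1C(=O)O[C@@H]2/C=C(/C)[C@H](OC(C)=O)/C=C/[C@](C)(O)C[C@@H](OC(=O)/C(C)=C\C)[C@H]12 | target

**Step count and risks**
Total step count: 15 (fragment A: steps 1–5; fragment B: steps 6–11; union and endgame: steps 12–15).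
Longest linear sequence: 10 steps (steps 6–11, then 12–15).

Steps most likely to fail:

1. Step 12. The facial selectivity that C8 is meant to impose at C7 in the allylation stage may be low or of the opposite sense, and it carries C6 with it. In the shared flask the lactol may also dehydrate, or the alkenylchromium may be protonated by the free C3 hydroxyl before it reaches C10. The fallback uncouples the two events and puts the first under catalyst control. It sets out from 17 and 8. Zerovalent-palladium-catalysed borylation of 17 (B2pin2, Pd2(dba)3, DMSO, 50 °C) should give the allylboronate methyl (2E,4R)-4-[(tert-butyldimethylsilyl)oxy]-6-oxo-2-[(4,4,5,5-tetramethyl-1,3,2-dioxaborolan-2-yl)methyl]hept-2-enoate F1. F1 is added to 8 under chiral phosphoric acid catalysis (the TRIP enantiomer matched to 6R, toluene, 0 °C) through a closed chair transition state in which the catalyst, not C8, selects the aldehyde face. Mild acid (PPTS, CH2Cl2) closes 18 to 19, which is now isolated and purified. 19 is then cyclised in a separate, highly dilute NiCl2/CrCl2 run (DMSO/THF), and the route is rejoined at 20.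

2. Step 9. The amine-catalysed coupling is slow, and during that time the α-silyloxy aldehyde may epimerise at C8 or decompose. The fallback replaces nucleophilic catalysis by a preformed acrylate α-anion equivalent (vinylalumination). It sets out from 13 and 3. Hydroalumination of 3 (i-Bu2AlH, N-methylmorpholine N-oxide, THF, 0 °C) should give [1-(methoxycarbonyl)ethenyl]diisobutylalane F2, which adds to 13 within hours at 0 °C without amine base and returns to the route at 15.

3. Step 15. The activated angeloyl group may isomerise from Z to E by reversible conjugate addition of DMAP, the hindered C8 hydroxyl may react slowly, and under amine base the lactone acyl group may migrate from O6 to the free O8. The fallback builds the Z alkene on an ester that is already in place. It sets out from 22. Carbodiimide esterification (EDC·HCl, DMAP, CH2Cl2, 0 °C) with 2-[bis(2,2,2-trifluoroethoxy)phosphoryl]propanoic acid should give quickly the phosphonate ester (3R,6R,7S,8R,10R)-3-acetoxy-8-{2-[bis(2,2,2-trifluoroethoxy)phosphoryl]propanoyloxy}-10-hydroxygermacra-1(2)E,4Z,11(13)-trien-12,6-olide F3. Still–Gennari olefination of F3 with acetaldehyde (KN(SiMe3)2, 18-crown-6, THF, −78 °C) should then give the Z-2-methylbut-2-enoate and return to the route at 25.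

Further compounds
F1 | step 12 | methyl (2E,4R)-4-[(tert-butyldimethylsilyl)oxy]-6-oxo-2-[(4,4,5,5-tetramethyl-1,3,2-dioxaborolan-2-yl)methyl]hept-2-enoate | COC(=O)/C(CB1OC(C)(C)C(C)(C)O1)=C/[C@H](O[Si](C)(C)C(C)(C)C)CC(C)=O
F2 | step 9 | [1-(methoxycarbonyl)ethenyl]diisobutylalane | C=C(C(=O)OC)[Al](CC(C)C)CC(C)C
F3 | step 15 | (3R,6R,7S,8R,10R)-3-acetoxy-8-{2-[bis(2,2,2-trifluoroethoxy)phosphoryl]propanoyloxy}-10-hydroxygermacra-1(2)E,4Z,11(13)-trien-12,6-olide | C=C1C(=O)O[C@@H]2/C=C(/C)[C@H](OC(C)=O)/C=C/[C@](C)(O)C[C@@H](OC(=O)C(C)P(=O)(OCC(F)(F)F)OCC(F)(F)F)[C@H]12
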